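Links are the product we count, at the outlet or at the end of each set-up.

    first end groups + second end groups → links (k1 = 0.069 M⁻¹ s⁻¹)
    first end groups + second end groups → rings, rate k2*[first end groups] as long as [second end groups] is above zero (k2 = 3.9 × 10⁻⁵ s⁻¹)
    first end groups → decomposition product (k3 = 3.5 × 10⁻⁶ s⁻¹)
    links → over-reaction product (k4 = 0.0011 s⁻¹)

| flask | first end groups | second end groups | time | remark |
|---|---|---|---|---|
| Sunday's | 0.050 M | 0.0500 M (fed, over 1.00 h) | 2.0 h | a stirred flask in which second end groups is dosed at a steady rate over 1.00 h without added volume, worked up at 2.0 h |
| Friday's | 0.050 M | 0.0500 M |  | one stirred flow tank at steady state, fed with the mixture as stated, mean residence time 2.0 h |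
| Monday's | 0.050 M | 0.0500 M | 2.0 h | a closed flask charged with all of it at once and left for 2.0 h |
| Wednesday's | 0.050 M (fed, over 1.00 h) | 0.0500 M | 2.0 h | a stirred flask in which first end groups is dosed at a steady rate over 1.00 h without added volume, worked up at 2.0 h |

* the set-up with the highest amount of links at the outlet or at the end, in percent of the first end groups put in ("none" if the first two lie within 2 percentage points) (Sunday's / Friday's / Monday's / Wednesday's / none)
* amount of links at the outlet or at the end, in percent of the first end groups put in, Sunday's
* amount of links at the outlet or at the end, in percent of the first end groups put in, Friday's
* amount of links at the outlet or at the end, in percent of the first end groups put in, Monday's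
* amount of links at the outlet or at the end, in percent of the first end groups put in, Wednesday's

- the stated concentrations are those of everything mixed, before any reaction; amounts are the same in each set-up
- the feed brings no volume worth counting
- run time (Sunday's): 2.0 h

The quantity we carry is the link lifetime, one over the constant of the step from links to over-reaction product: 15.2 min. It is shorter than the run, so we treat links as near a quasi-steady state and estimate the amount on hand as the link-forming rate one lifetime before the end, times the lifetime.

We reckon this for Monday's closed flask, at 1.75 h. In Monday's flask links start forming at 0.621 M h⁻¹. The link-forming step is second order and both end groups fall together, so that step's own consumption divides the rate by 515. Ring closure, first order in first end groups, divides it by a further 1.30. Decomposition is slower than ring closure, so we set it aside. The accumulated slowing leaves 9.27 × 10⁻⁴ M h⁻¹, and one lifetime of that is 0.468% of the first end groups put in.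

The forecast names Friday's, with 8.7% there (8.3% to 9.1%), 1.9% for Sunday's, 1.9% for Wednesday's and 0.52% for Monday's. Our Monday's figure lies below its number. Its ground is that the tank “keeps making links right up to the outlet”.

The simulation gives Friday's: 8.66% there, 1.96% for Sunday's, 2.01% for Wednesday's and 0.564% for Monday's. The loss of links to over-reaction product is what puts the tank ahead: with that step struck out, Friday's tank holds 77.3% and Monday's flask 93.0%, a lead of 16 percentage points for Monday's. With the step in place, Friday's tank forms links steadily at 0.0193 M h⁻¹, from 17.4% of first end groups unreacted and 0.00893 M of second end groups, which is faster than the rate we reckoned for Monday's flask at 1.75 h. Outflow from Friday's tank over the mean residence time of 2.0 h trims the lifetime to 13.5 min, and that rate over that time comes to 8.66% of the first end groups put in.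

(The numbers of this flask were set for the occasion; what happens was integrated by code.)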